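## Retrosynthetic overview
- Daphnodorin C ⇐ global O‑debenzylation and de‑bromination of the spiro‑coumaranone **23**. The coumaranone ring is formed last, by oxidative C3′–O closure of the 2″‑hydroxyaroyl dihydrobenzofuran **22**.
- **22** ⇐ trans dihydrobenzofuran ester **18**, converted by DIBAL, Ar″Li addition and oxidation. The dihydrobenzofuran, including C2′, comes from Rh‑carbene benzylic C–H insertion of aryldiazoacetate **16**, built on C8 of the (S)‑flavan **12**.
- (S)‑Flavan **12** ⇐ ketoreductase reduction of dihydrochalcone **10**, then Mitsunobu ring closure. **10** comes from 2,4,6‑trihydroxybenzaldehyde and 4‑benzyloxyacetophenone.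
- Ring order: chroman, then dihydrobenzofuran, then spiro‑coumaranone.

Assumptions:
- A commercial KRED panel contains an (R)‑selective hit for ketone **10**.
- NBS brominates C8 rather than C6 of flavan **12**, as it does for catechin‑type ethers.
- C3′ of **17–22** is epimerizable and is reset in Step 19.

---

## Route

**Step 1**
Reactants: **1** phloroglucinol
Product: **2** 1,3,5‑tris(benzyloxy)benzene
Conditions: BnBr (3.3 equiv), K2CO3, DMF, 60 °C
Reagents that add atoms: benzyl bromide, BrCc1ccccc1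
Why: Williamson O‑alkylation of all three equivalent phenols gives an electron‑rich arene that is later used as the Ar″ unit.

**Step 2**
Reactants: **2**
Product: **3** 2,4,6‑tribromo‑1,3,5‑tris(benzyloxy)benzene
Conditions: NBS (3.3 equiv), CH2Cl2, 0 °C → rt
Reagents that add atoms: N‑bromosuccinimide, BrN1C(=O)CCC1=O
Why: Electrophilic aromatic bromination at all three equivalent positions gives a symmetrical aryl bromide, so there is no regiochemistry issue. Two Br atoms remain as blocking groups that keep the later phenoxide ring from being halogenated, and they are removed in Step 20.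

**Step 3**
Reactants: **4** 2,4,6‑trihydroxybenzaldehyde; **5** 4‑(benzyloxy)benzyl chloride
Product: **6** 4‑O‑(4‑benzyloxybenzyl)‑2,6‑dihydroxybenzaldehyde
Conditions: CsHCO3, KI (cat.), MeCN, 80 °C
Reagents that add atoms: none
Why: Cs‑bicarbonate Williamson alkylation selectively alkylates the most acidic para‑OH, because the two ortho‑OH groups are chelated to the CHO.

**Step 4**
Reactants: **6**
Product: **7** 6‑benzyloxy‑2‑hydroxy‑4‑(4‑benzyloxybenzyloxy)benzaldehyde
Conditions: BnBr (1.0 equiv), K2CO3, acetone, 50 °C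
Reagents that add atoms: benzyl bromide, BrCc1ccccc1
Why: The two ortho‑OH groups are equivalent, so statistical mono‑benzylation gives one product, and the other OH is O8a, the future chroman oxygen. Unreacted **6** is recycled.

**Step 5**
Reactants: **7**; **8** 4′‑benzyloxyacetophenone
Product: **9** (E)‑chalcone
Conditions: KOH (6 equiv), EtOH/THF, rt → 40 °C, 48 h
Reagents that add atoms: none
Why: Claisen–Schmidt condensation gives the thermodynamic E‑enone.

**Step 6**
Reactants: **9**
Product: **10** dihydrochalcone, 1‑(4‑BnO‑phenyl)‑3‑aryl‑propan‑1‑one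
Conditions: H2 (1 atm), Pd/C(ethylenediamine), THF, rt
Reagents that add atoms: none
Why: Ethylenediamine‑poisoned Pd/C reduces the C=C bond chemoselectively without cleaving the benzyl or benzylic aryl ethers.

**Step 7**
Reactants: **10**
Product: **11** (R)‑1‑(4‑benzyloxyphenyl)‑3‑aryl‑propan‑1‑ol
Conditions: ketoreductase (KRED, NADPH‑dependent alcohol dehydrogenase, oxidoreductase class), NADP+ (cat.), iPrOH (20% v/v) for cofactor recycling, DMSO (10%), KPi pH 7, 30 °C
Reagents that add atoms: none
Why: This is the first stereocenter, set by enzymatic asymmetric catalysis. The enzyme delivers hydride to one face of the prochiral aryl ketone to give the (R)‑carbinol, which becomes (2S) after the inversion in Step 8.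

**Step 8**
Reactants: **11**
Product: **12** (2S)‑5‑benzyloxy‑2‑(4‑benzyloxyphenyl)‑7‑(4‑benzyloxybenzyloxy)chromane
Conditions: PPh3, DIAD, THF (0.02 M), 0 °C → rt
Reagents that add atoms: none
Why: Intramolecular Mitsunobu SN2 by the ortho phenol at the benzylic carbinol inverts it, giving the 2S chroman. Dilution suppresses oligomerization.

**Step 9**
Reactants: **12**
Product: **13** 8‑bromo‑flavan
Conditions: NBS (1.0 equiv), CH2Cl2, −78 → −40 °C
Reagents that add atoms: N‑bromosuccinimide, BrN1C(=O)CCC1=O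
Why: Electrophilic bromination goes to C8, the most nucleophilic A‑ring site flanked by O7 and O1. C2 is untouched.

**Step 10**
Reactants: **13**
Product: **14** ethyl 2‑(flavan‑8‑yl)‑2‑oxoacetate
Conditions: n‑BuLi (1.1 equiv), THF, −78 °C, 20 min; transfer into diethyl oxalate (3 equiv), THF, −78 °C
Reagents that add atoms: diethyl oxalate, CCOC(=O)C(=O)OCC
Why: Br/Li exchange, assisted by the two ortho alkoxy groups, gives the aryllithium. Inverse addition to excess oxalate stops the reaction at the mono‑acylation (α‑keto ester) stage.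

**Step 11**
Reactants: **14**
Product: **15** tosylhydrazone of **14**
Conditions: TsNHNH2 (1.5 equiv), MeOH/THF 1:1, 60 °C, 16 h
Reagents that add atoms: p‑toluenesulfonylhydrazide, Cc1ccc(cc1)S(=O)(=O)NN
Why: Condensation at the activated α‑keto‑ester carbonyl. Acid is avoided because of the PMB‑like aryl ether.

**Step 12**
Reactants: **15**
Product: **16** ethyl 2‑diazo‑2‑(flavan‑8‑yl)acetate
Conditions: DBU (1.2 equiv), CH2Cl2, rt, 1 h, dark; use immediately
Reagents that add atoms: none
Why: Bamford–Stevens elimination of p‑toluenesulfinate gives the stabilized donor/acceptor diazo compound.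

**Step 13**
Reactants: **16**
Product: **17** ethyl (2′R,3′S)‑cis‑2′‑(4‑BnO‑phenyl)‑dihydrofuro[2,3‑h]chromane‑3′‑carboxylate
Conditions: Rh2(S‑PTTL)4 (1 mol%), CH2Cl2, 0 °C → rt
Reagents that add atoms: none
Why: The chiral dirhodium carbene inserts into the activated benzylic O–CH2 C–H of the 7‑O‑(4‑benzyloxybenzyl) ether in a 1,5‑sense. The catalyst sets C2′ and the kinetic cis relationship. Catalyst enantiomer (S or R) is chosen by one screening run to give the 2′R ester, which corresponds to the target's C2′ (S).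

**Step 14**
Reactants: **17**
Product: **18** trans ester (2′R,3′R)
Conditions: NaOEt (0.3 equiv), EtOH/THF, rt, 4 h
Reagents that add atoms: none
Why: Base epimerizes the acidic C3′–H to the thermodynamic trans isomer. C2′ is not acidic, and E1cB ring opening is stereoelectronically disfavoured.

**Step 15**
Reactants: **18**
Product: **19** aldehyde (2′R,3′R)
Conditions: DIBAL‑H (1.2 equiv), toluene/CH2Cl2, −78 °C; Rochelle salt work‑up
Reagents that add atoms: none
Why: Partial reduction of the hindered ester stops at the aldehyde at −78 °C, and the aldehyde is used at once.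

**Step 16**
Reactants: **19**; **3**
Product: **20** diaryl carbinol, Ar″CH(OH)–C3′, C3′ trans, carbinol carbon unspecified
Conditions: **3** (1.3 equiv), n‑BuLi (1.3 equiv), THF, −78 °C, 30 min; then **19**, −78 → −20 °C
Reagents that add atoms: none
Why: Selective mono Br/Li exchange of the symmetrical tribromide gives one aryllithium, which adds 1,2 to the aldehyde. The carbinol stereocenter is destroyed in the next step.

**Step 17**
Reactants: **20**
Product: **21** aryl ketone
Conditions: Dess–Martin periodinane (2 equiv), NaHCO3, CH2Cl2, rt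
Reagents that add atoms: none
Why: Mild oxidation of the secondary diaryl carbinol to the 2,4,6‑tris(benzyloxy)‑3,5‑dibromobenzoyl ketone.

**Step 18**
Reactants: **21**
Product: **22** 2″‑hydroxy ketone
Conditions: BCl3 (1.1 equiv), pentamethylbenzene (3 equiv), CH2Cl2, −78 °C, 30 min
Reagents that add atoms: none
Why: Carbonyl‑chelated BCl3 cleaves one benzyl ether ortho to the ketone. The two ortho OBn groups are equivalent, so a single product forms, and pentamethylbenzene traps the benzyl cation.

**Step 19**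
Reactants: **22**
Product: **23** protected spiro‑coumaranone, 2′S, spiro S
Conditions: KHMDS (2.5 equiv), THF, −78 °C, 30 min; then I2 (1.2 equiv), −78 → 0 °C
Reagents that add atoms: none
Why: The phenoxide/enolate dianion is iodinated at C3′ anti to the C2′ aryl, and the phenoxide then displaces iodide in a 5‑exo SN2 with inversion. This is an oxidative C–O coupling that puts the new C–O bond cis to the C2′ aryl and the aroyl group trans, which is the target configuration. The phenoxide ring is blocked by Br, so it cannot be iodinated.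

**Step 20**
Reactants: **23**
Product: **24** Daphnodorin C
Conditions: H2 (1 atm), Pd(OH)2/C, Et3N (5 equiv), THF/MeOH 1:1, rt, 24 h
Reagents that add atoms: none
Why: Hydrogenolysis removes the five benzyl ethers and the two aryl bromides. The C2–O, C2′–O and spiro C–O bonds and the stereocenters are retained under these mild conditions.

---

## Compound list
1 | phloroglucinol | Oc1cc(O)cc(O)c1 | starting material
2 | 1,3,5‑tris(benzyloxy)benzene | O(Cc1ccccc1)c1cc(OCc2ccccc2)cc(OCc2ccccc2)c1 | intermediate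
3 | 2,4,6‑tribromo‑1,3,5‑tris(benzyloxy)benzene | Brc1c(OCc2ccccc2)c(Br)c(OCc2ccccc2)c(Br)c1OCc1ccccc1 | intermediate
4 | 2,4,6‑trihydroxybenzaldehyde | O=Cc1c(O)cc(O)cc1O | starting material
5 | 4‑(benzyloxy)benzyl chloride | ClCc1ccc(OCc2ccccc2)cc1 | starting material
6 | 4‑O‑(4‑benzyloxybenzyl)‑2,6‑dihydroxybenzaldehyde | O=Cc1c(O)cc(OCc2ccc(OCc3ccccc3)cc2)cc1O | intermediate
7 | 6‑benzyloxy‑2‑hydroxy‑4‑(4‑benzyloxybenzyloxy)benzaldehyde | O=Cc1c(O)cc(OCc2ccc(OCc3ccccc3)cc2)cc1OCc1ccccc1 | intermediate
8 | 4′‑benzyloxyacetophenone | CC(=O)c1ccc(OCc2ccccc2)cc1 | starting material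
9 | (E)‑chalcone | O=C(/C=C/c1c(O)cc(OCc2ccc(OCc3ccccc3)cc2)cc1OCc1ccccc1)c1ccc(OCc2ccccc2)cc1 | intermediate
10 | dihydrochalcone | O=C(CCc1c(O)cc(OCc2ccc(OCc3ccccc3)cc2)cc1OCc1ccccc1)c1ccc(OCc2ccccc2)cc1 | intermediate
11 | (R)‑1‑(4‑benzyloxyphenyl)‑3‑aryl‑propan‑1‑ol | O[C@H](CCc1c(O)cc(OCc2ccc(OCc3ccccc3)cc2)cc1OCc1ccccc1)c1ccc(OCc2ccccc2)cc1 | intermediate
12 | (2S)‑5‑BnO‑2‑(4‑BnO‑phenyl)‑7‑(4‑BnO‑benzyloxy)chromane | O(Cc1ccccc1)c1cc(OCc2ccc(OCc3ccccc3)cc2)cc2O[C@H](c3ccc(OCc4ccccc4)cc3)CCc12 | intermediate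
13 | 8‑bromo derivative of 12 | O(Cc1ccccc1)c1cc(OCc2ccc(OCc3ccccc3)cc2)c(Br)c2O[C@H](c3ccc(OCc4ccccc4)cc3)CCc12 | intermediate
14 | ethyl flavan‑8‑yl glyoxylate | O(Cc1ccccc1)c1cc(OCc2ccc(OCc3ccccc3)cc2)c(C(=O)C(=O)OCC)c2O[C@H](c3ccc(OCc4ccccc4)cc3)CCc12 | intermediate
15 | tosylhydrazone of 14 | O(Cc1ccccc1)c1cc(OCc2ccc(OCc3ccccc3)cc2)c(C(=NNS(=O)(=O)c5ccc(C)cc5)C(=O)OCC)c2O[C@H](c3ccc(OCc4ccccc4)cc3)CCc12 | intermediate
16 | ethyl 2‑diazo‑2‑(flavan‑8‑yl)acetate | O(Cc1ccccc1)c1cc(OCc2ccc(OCc3ccccc3)cc2)c(C(=[N+]=[N-])C(=O)OCC)c2O[C@H](c3ccc(OCc4ccccc4)cc3)CCc12 | intermediate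
17 | cis dihydrobenzofuran ester (2′R,3′S) | CCOC(=O)[C@H]2c1c(cc(OCc3ccccc3)c3c1O[C@H](c1ccc(OCc4ccccc4)cc1)CC3)O[C@H]2c1ccc(OCc4ccccc4)cc1 | intermediate
18 | trans dihydrobenzofuran ester (2′R,3′R) | CCOC(=O)[C@@H]2c1c(cc(OCc3ccccc3)c3c1O[C@H](c1ccc(OCc4ccccc4)cc1)CC3)O[C@H]2c1ccc(OCc4ccccc4)cc1 | intermediate
19 | trans aldehyde | O=C[C@@H]2c1c(cc(OCc3ccccc3)c3c1O[C@H](c1ccc(OCc4ccccc4)cc1)CC3)O[C@H]2c1ccc(OCc4ccccc4)cc1 | intermediate
20 | diaryl carbinol (carbinol carbon unspecified) | OC(c1c(OCc5ccccc5)c(Br)c(OCc5ccccc5)c(Br)c1OCc5ccccc5)[C@@H]2c1c(cc(OCc3ccccc3)c3c1O[C@H](c1ccc(OCc4ccccc4)cc1)CC3)O[C@H]2c1ccc(OCc4ccccc4)cc1 | intermediate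
21 | tris(benzyloxy)dibromobenzoyl ketone | O=C(c1c(OCc5ccccc5)c(Br)c(OCc5ccccc5)c(Br)c1OCc5ccccc5)[C@@H]2c1c(cc(OCc3ccccc3)c3c1O[C@H](c1ccc(OCc4ccccc4)cc1)CC3)O[C@H]2c1ccc(OCc4ccccc4)cc1 | intermediate
22 | 2″‑hydroxy ketone | O=C(c1c(O)c(Br)c(OCc5ccccc5)c(Br)c1OCc5ccccc5)[C@@H]2c1c(cc(OCc3ccccc3)c3c1O[C@H](c1ccc(OCc4ccccc4)cc1)CC3)O[C@H]2c1ccc(OCc4ccccc4)cc1 | intermediate
23 | protected spiro‑coumaranone | O=C1c2c(OCc4ccccc4)c(Br)c(OCc4ccccc4)c(Br)c2O[C@]12c1c(cc(OCc4ccccc4)c3c1O[C@H](c1ccc(OCc4ccccc4)cc1)CC3)O[C@H]2c1ccc(OCc4ccccc4)cc1 | intermediate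
24 | Daphnodorin C | O=C1c2c(O)cc(O)cc2O[C@]12c1c(cc(O)c3c1O[C@H](c1ccc(O)cc1)CC3)O[C@H]2c1ccc(O)cc1 | target

---

**Total steps:** 20 numbered steps. **Longest linear sequence:** 18 steps, from **4** through Step 3 to Step 20. The Ar″ branch (Steps 1–2) joins at Step 16.

**Three steps most likely to fail**

1. **Step 19, oxidative spirocyclization.** The risks are wrong C3′ diastereoselectivity if the closure is SN1‑like, and elimination to the 3‑aroylbenzofuran.
   - Fallback: switch to a single‑electron oxidative C–O coupling of the mono‑phenol **22** (Cu(OAc)2/O2 or Ag2O). This does not rely on an α‑iodide and SN2 inversion; diastereomers are then separated by HPLC.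

2. **Step 13, Rh‑catalysed C–H insertion.** The 2,6‑dialkoxyaryl diazoacetate is hindered, and the competing chroman C2–H insertion could erode yield and ee.
   - Fallback: set C2′ by Ru‑catalysed dynamic‑kinetic‑resolution transfer hydrogenation of the α‑aryl‑β‑keto ester (made from the arylacetate and 4‑benzyloxybenzoyl chloride), followed by Mitsunobu O‑cyclization with inversion.

3. **Step 16, hindered aryllithium addition.** The tribromide‑derived Ar″Li may add poorly to the α‑branched aldehyde or suffer halogen scrambling.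
   - Fallback: make the aryl–C(=O) bond electrophilically. Hydrolyse **18** to the acid, form the acid chloride, and acylate 1,3,5‑tris(benzyloxy)‑2,4,6‑tribromo‑free arene **2** under mild SnCl4. Then block the ring positions with Br and continue from Step 18.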